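(The readings were generated by integration with constants of no real substance, noise included.)

The four flasks carry the same amounts, 0.50 M of Q, 0.350 M of X, 0.500 M of J and 0.500 M of Z, and differ in when X or J goes in.

in all of them: Q 0.50 M

|  | X | J | Z | remark | time |
|---|---|---|---|---|---|
| gamma | 0.35 M | 0.50 M | 0.50 M | run made earlier |  |
| beta | 0.35 M | 0.50 M | 0.25 M | run made earlier |  |
| alpha | 0.35 M | 0.50 M | 0.38 M | run made earlier |  |
| theta | 0.35 M | 0.25 M | 0.50 M | run made earlier |  |
| south-east | 0.350 M | 0.500 M | 0.500 M | everything together at the start | 3.0 h |
| east | 0.350 M (fed, over 2.0 h) | 0.500 M | 0.500 M | all else is in the flask from the start; the feed brings no volume worth counting | 3.0 h |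
| west | 0.350 M (fed, over 30 min) | 0.500 M | 0.500 M | all else is in the flask from the start; the feed brings no volume worth counting | 3.0 h |
| south | 0.350 M | 0.500 M (fed, over 2.0 h) | 0.500 M | all else is in the flask from the start; the feed brings no volume worth counting | 3.0 h |

gamma run (percent of the Q charged)

| time / h | D / % |
|---|---|
| 0.200 | 34.7 |
| 0.667 | 28.6 |
| 1.00 | 25.6 |
| 1.50 | 21.8 |
| 2.50 | 15.4 |
| 3.00 | 13.1 |

beta run (percent of the Q charged)

| time / min | D / % |
|---|---|
| 8.00 | 44.1 |
| 15.0 | 43.3 |
| 25.0 | 41.1 |
| 40.0 | 37.8 |
| 60.0 | 35.0 |
| 120 | 28.2 |

alpha run (percent of the Q charged)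

| time / min | D / % |
|---|---|
| 20.0 | 37.3 |
| 40.0 | 32.9 |
| 50.0 | 30.9 |
| 80.0 | 26.6 |
| 90.0 | 25.6 |
| 120 | 22.8 |

theta run (percent of the Q charged)

| time / min | D / % |
|---|---|
| 10.0 | 36.5 |
| 25.0 | 32.6 |
| 50.0 | 28.2 |
| 80.0 | 24.1 |
| 120 | 19.5 |

(each reading ± 0.3 percentage points)

- the best flask by amount of D, in percent of the Q charged; "all alike" if 1.5 percentage points covers them all (south-east / east / west / south / all alike)
- amount of D at the end, in percent of the Q charged, south-east
- amount of D at the end, in percent of the Q charged, east
- amount of D at the end, in percent of the Q charged, west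
- amount of D at the end, in percent of the Q charged, south

I follow the rate at which D fades, not the concentrations. Beta's readings fall from their first, at 8.00 min, so making D takes less time than that, far less than the slow feed and less than the quick one. After that, I read the fade of D as an apparent first-order coefficient, the fall of ln(D) per unit time, and it drifts during a run. In gamma the rate is 0.414 h⁻¹ early and 0.340 h⁻¹ late, a slowing by a factor 0.821. Over the whole run it is 0.348 h⁻¹.

With Z at half the charge, in beta, the rate is 0.240 h⁻¹, a factor 0.690. With J at half the charge, in theta, it is 0.342 h⁻¹, a factor 0.983. So Z slows the fade when it is scarcer and J hardly does.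

Accumulated over 3.0 h, the gamma rate leaves 35.2% of what was made at the start. Gamma's first reading, carried back, says 37.2% was made, which gives 13.1% for south-east.

For a feed I assume the same share is made, evenly over the feed, and I average what remains. This is the survival factor 50.9%, the fraction of the D made that still stands at the end, here for east. So east gives 18.9%. West has 38.5% and gives 14.3%.

Theta's first reading, carried back, says 38.6% was made. A straight line from gamma through theta to no J gives 40.0%, and with south-east's survival south gives 14.1%. East stands above the others.

The forecast names east, with 13.2%, 19%, 14.7% and 14.7% for south-east, east, west and south, on the ground that “D is made later and so decays less”, and it stands above my west and above my south.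

South-east ends at 13.5%, east at 19.8%, west at 14.9% and south at 14.7%, so east is best.

    Q + X ⇌ D (K = 79.0 M⁻¹, k = 1.20 M⁻¹ min⁻¹)
    J + X → L (k = 0.0920 M⁻¹ min⁻¹)
    Z + X → E (k = 0.810 M⁻¹ min⁻¹)
    2 X → G (k = 0.0370 M⁻¹ min⁻¹)

At the end of its feed, 2.00 h, the east flask held 27.4% of D. East over south-east is 1.47, and my survival factors give 1.45. With beta's fade the same feed has a survival factor of 62.5%, and beta's 45.5% made then gives 28.4% at 0.25 M of Z. The neighbour flask, fed like east with 0.20 M of Z, less, ends at 33.1%.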